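Every part of the solid substrate charged stays somewhere, yet the violet run at 4.00 h reads 10.6% target and 0% solid. So 89.4% of that charge stands in forms I don't read.

| flask | solid substrate | partner | remark | time |
|---|---|---|---|---|
| violet | 28 mM | 50 mM | run made earlier |  |
| green | 44 mM | 50 mM | run made earlier |  |
| red | 20 mM | 75 mM | run made earlier |  |
| flask | 20 mM | 50.0 mM |  | 10 h |

| run | time / h | target / % | solid substrate / % |
|---|---|---|---|
| violet | 0.667 | 4.2 | 66.7 |
| violet | 2.00 | 9.2 | 33.7 |
| violet | 4.00 | 10.6 | 0 |
| violet | 5.00 | 9.1 | 0 |
| violet | 8.00 | 5.3 | 0.3 |
| violet | 10.0 | 4.1 | 0 |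
| green | 0.833 | 2.9 | 75.2 |
| green | 1.33 | 5.8 | 67.1 |
| green | 2.00 | 5.7 | 58.0 |
| green | 4.00 | 5.7 | 33.9 |
| green | 6.00 | 6.4 | 12.3 |
| green | 10.0 | 2.5 | 0.3 |
| red | 0.833 | 8.2 | 44.9 |
| red | 2.50 | 16.1 | 0 |
| red | 5.00 | 11.6 | 0.5 |
| red | 8.00 | 6.5 | 0 |
| red | 10.0 | 4.4 | 0.3 |

(standard deviation of a reading: 0.5 percentage points)

- the target standing at 10 h, as a percentage of the solid substrate charged
- the change that raises the amount of target at 10 h, in percent of the solid substrate charged most ("none" if none brings more than 2 percentage points) (larch / alder / maple / none)
- amount of target at 10 h, in percent of the solid substrate charged, after alder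

- larch: doubling the amount of partner, all else as stated
- alder: doubling the dissolution coefficient of the solid substrate, all else as stated
- maple: doubling the solubility of the solid substrate, all else as stated

- solid substrate is a solid; its amount is given per volume of the solution
- at the start none of the solid substrate is in solution

I solve the two ends and join them. Early in violet, target climbs while solid lasts. Violet's highest reading comes at 4.00 h, and I scale that time with the charge, so I put the flask's peak near 2.86 h. Green's highest reading holds 0.949 of violet's amount, so I carry the amount across. So I estimate the flask's peak at 14.8% of its charge.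

Late, I treat target's fall as exponential: violet reads 0.158 h⁻¹, red 0.173 h⁻¹, and I take 0.166 h⁻¹. I call 1.18 the fall number: the e-foldings target makes between peak and reading. By this reckoning the flask keeps 30.7% of its peak, so I commit to 4.55%.

Is one number enough? On green the same reckoning gives 3.65% against a reading of 2.5%. That misses by 1.1 percentage points, and the scatter is 0.5 points. So it is rough.

The forecast says 4.9%, which is higher than mine, with best none and 4.4% after alder. Its ground is: “Each change mainly speeds formation, so the target decays longer.” I share its choice of best: red, with this charge and more partner, reads 4.4% at 10.0 h, below my 4.55%.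

The flask gives 4.07%, and best is none: larch moves it by 0.66 points, alder by −0.01 points, maple by −0.056 points, and alder leaves 4.06%.

    2 partner → self-condensation product (k = 11.4 L mol⁻¹ h⁻¹)
    2 dissolved substrate → side product (k = 24.6 L mol⁻¹ h⁻¹)
    solid substrate ⇌ dissolved substrate, rate k3*(cs3 - [dissolved substrate]) while solid is left; crystals form when [dissolved substrate] > cs3 (solubility = 13.0 mM, k = 1.70 h⁻¹)
    dissolved substrate + partner ⇌ target (K = 30.0 L mol⁻¹, k = 10.9 L mol⁻¹ h⁻¹)

In this flask each of the three changes stays below the 2 points that counts. Read at 6.0 h, the neighbour flask has a fall number of 0.521, which gives 8.79%. It stands at 8.72% target, beside 70.8% side product.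

Readings and results come from a simulation from invented constants, noise included.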